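The cyclohexane is cut at C9a–C1 and C9–C10. The feature exploited is that N4 is bonded to C9a and to C3, with only C2 separating C3 from C1: the alkene C9=C9a can therefore sit as a ring-locked Z-enamide in a preformed azepinone (N4, C5–C9, C9a), while a 2-silyloxydiene C1=C12–C11=C10 is attached through C2 to C3. One intramolecular Diels–Alder reaction then closes cyclohexene and pyrrolidine onto the seven-membered ring and fixes C1, C9a, C9 and C10 from the aspartate-derived C3. The precursor is an N-substituted 1,3,4,5-tetrahydroazepin-2-one bearing an (E,Z)-silyloxydiene side chain; lactones, methyl groups and N-oxide follow under substrate control.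

Key step: step 13

Remark: the configuration is taken as the target SMILES encodes it (H-11, H-12, H-13 mutually cis; N–O anti to the C3 lactone); locants follow the target's numbering (N4, C1–C3, C5–C9, C9a, C10–C13, C18–C21); TBDPS = tert-butyldiphenylsilyl, TBS = tert-butyldimethylsilyl, Boc = tert-butoxycarbonyl.

Step 1
Reactants: 1 N-Boc-L-aspartic acid 4-methyl ester
Product: 3 methyl (3S)-3-(Boc-amino)-4-hydroxybutanoate, via mixed isobutyl carbonic anhydride 2 (not isolated)
Conditions: i-BuOCOCl, N-methylmorpholine, THF, −15 °C; then NaBH4, H2O, −15 → 0 °C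
Reagents that add atoms: none
Why: Mixed-anhydride activation followed by borohydride reduction converts only the free α-carboxyl group into the carbinol, leaving methyl ester, carbamate and the stereocentre untouched.

Step 2
Reactants: 3 methyl (3S)-3-(Boc-amino)-4-hydroxybutanoate
Product: 4 methyl (3S)-3-(Boc-amino)-4-(TBDPS-oxy)butanoate
Conditions: TBDPSCl, imidazole, DMF, 0 °C → rt
Reagents that add atoms: tert-butyl(chloro)diphenylsilane, CC(C)(C)[Si](Cl)(c1ccccc1)c1ccccc1
Why: Silyl ether formation at the primary alcohol is fast and blocks lactonisation onto the methyl ester.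

Step 3
Reactants: 4 methyl (3S)-3-(Boc-amino)-4-(TBDPS-oxy)butanoate
Product: 5 methyl (3S)-3-amino-4-(TBDPS-oxy)butanoate
Conditions: CF3CO2H, CH2Cl2, 0 °C → rt; aq. NaHCO3
Reagents that add atoms: none
Why: Acidolysis of the tert-butyl carbamate proceeds under conditions that the TBDPS ether and the methyl ester tolerate.

Step 4
Reactants: 5 methyl (3S)-3-amino-4-(TBDPS-oxy)butanoate
Product: 6 methyl (3S)-3-(2-nitrophenylsulfonylamino)-4-(TBDPS-oxy)butanoate
Conditions: 2-NO2C6H4SO2Cl, Et3N, CH2Cl2, 0 °C
Reagents that add atoms: 2-nitrobenzenesulfonyl chloride, O=S(=O)(Cl)c1ccccc1[N+](=O)[O-]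
Why: Sulfonylation gives an acidic sulfonamide that can be alkylated exactly once (first stage of the Fukuyama amine synthesis).

Step 5
Reactants: 6 methyl (3S)-3-(2-nitrophenylsulfonylamino)-4-(TBDPS-oxy)butanoate; 7 allyl bromide
Product: 8 methyl (3S)-3-[allyl(2-nitrophenylsulfonyl)amino]-4-(TBDPS-oxy)butanoate
Conditions: K2CO3, DMF, rt
Reagents that add atoms: allyl bromide (7), C=CCBr
Why: Fukuyama N-alkylation of the sulfonamide anion with the allylic halide stops cleanly at monoallylation.

Step 6
Reactants: 8 methyl (3S)-3-[allyl(2-nitrophenylsulfonyl)amino]-4-(TBDPS-oxy)butanoate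
Product: 9 methyl (3S)-3-(allylamino)-4-(TBDPS-oxy)butanoate
Conditions: PhSH, K2CO3, MeCN, rt
Reagents that add atoms: none
Why: Thiolate-induced nucleophilic aromatic substitution removes the nitrophenylsulfonyl group (Fukuyama deprotection) without touching ester or silyl ether.

Step 7
Reactants: 9 methyl (3S)-3-(allylamino)-4-(TBDPS-oxy)butanoate; 10 pent-4-enoyl chloride
Product: 11 methyl (3S)-3-[allyl(pent-4-enoyl)amino]-4-(TBDPS-oxy)butanoate
Conditions: Et3N, DMAP (cat.), CH2Cl2, 0 °C → rt
Reagents that add atoms: pent-4-enoyl chloride (10), C=CCCC(=O)Cl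
Why: N-Acylation of the secondary amine with the acid chloride gives the tertiary amide that carries both metathesis partners.

Step 8
Reactants: 11 methyl (3S)-3-[allyl(pent-4-enoyl)amino]-4-(TBDPS-oxy)butanoate
Product: 13 methyl (3S)-4-(TBDPS-oxy)-3-(2-oxo-2,3,4,5-tetrahydro-1H-azepin-1-yl)butanoate, via metathesis lactam 12 (not isolated)
Conditions: second-generation Grubbs catalyst RuCl2(=CHPh)(PCy3)(H2IMes) (3 mol%), PhMe (5 mM), 60 °C; then RuHCl(CO)(PPh3)3 (5 mol%), 110 °C
Reagents that add atoms: none
Why: Ring-closing metathesis closes the seven-membered lactam with loss of ethene, and ruthenium hydride alkene isomerisation then moves C8=C9 into conjugation with nitrogen, giving the enamide C9=C9a that the ring holds Z.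

Step 9
Reactants: 13 methyl (3S)-4-(TBDPS-oxy)-3-(2-oxo-2,3,4,5-tetrahydro-1H-azepin-1-yl)butanoate
Product: 14 (3S)-4-(TBDPS-oxy)-3-(2-oxo-2,3,4,5-tetrahydro-1H-azepin-1-yl)butanal
Conditions: i-Bu2AlH (1.1 equiv), CH2Cl2, −78 °C; MeOH, then aq. potassium sodium tartrate
Reagents that add atoms: none
Why: Low-temperature hydride reduction stops at the aluminium hemiacetal of the ester, which is far more electrophilic than the tertiary enamide lactam, and releases the aldehyde on work-up.

Step 10
Reactants: 14 (3S)-4-(TBDPS-oxy)-3-(2-oxo-2,3,4,5-tetrahydro-1H-azepin-1-yl)butanal; 15 pentan-2-one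
Product: 17 1-[(2S)-1-(TBDPS-oxy)-4-hydroxy-6-oxononan-2-yl]-1,3,4,5-tetrahydro-2H-azepin-2-one (both C4 epimers), via lithium pent-1-en-2-olate 16 (not isolated)
Conditions: LiN(i-Pr)2, THF, −78 °C; then 14, −78 °C; AcOH
Reagents that add atoms: pentan-2-one (15), CCCC(C)=O
Why: Kinetic deprotonation of the ketone at its methyl group and directed aldol addition at −78 °C outrun enolisation or β-elimination of the β-amido aldehyde, and the new carbinol centre is erased in the next step.

Step 11
Reactants: 17 1-[(2S)-1-(TBDPS-oxy)-4-hydroxy-6-oxononan-2-yl]-1,3,4,5-tetrahydro-2H-azepin-2-one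
Product: 19 1-[(2S,4E)-1-(TBDPS-oxy)-6-oxonon-4-en-2-yl]-1,3,4,5-tetrahydro-2H-azepin-2-one, via C4 mesylate 18 (not isolated)
Conditions: MsCl, Et3N (excess), CH2Cl2, 0 °C → rt
Reagents that add atoms: none
Why: Mesylation and E1cB elimination of the β-hydroxy ketone give the conjugated enone as its thermodynamically preferred E isomer (C1=C12).

Step 12
Reactants: 19 1-[(2S,4E)-1-(TBDPS-oxy)-6-oxonon-4-en-2-yl]-1,3,4,5-tetrahydro-2H-azepin-2-one
Product: 20 1-[(2S,4E,6Z)-6-(TBS-oxy)-1-(TBDPS-oxy)nona-4,6-dien-2-yl]-1,3,4,5-tetrahydro-2H-azepin-2-one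
Conditions: TBSOTf, Et3N, CH2Cl2, −78 → 0 °C
Reagents that add atoms: tert-butyldimethylsilyl trifluoromethanesulfonate, CC(C)(C)[Si](C)(C)OS(=O)(=O)C(F)(F)F
Why: Soft enolisation (silyl triflate and amine) removes an α′ proton at C10 to give the cross-conjugated 2-silyloxydiene, and allylic strain places ethyl cis to the silyloxy group (Z), so both diene termini carry their substituents outside.

Step 13
Reactants: 20 1-[(2S,4E,6Z)-6-(TBS-oxy)-1-(TBDPS-oxy)nona-4,6-dien-2-yl]-1,3,4,5-tetrahydro-2H-azepin-2-one
Product: 21 tricyclic C11=C12 silyl enol ether (cyclohexene fused to pyrrolidine and azepin-5-one; H-9/H-9a cis; H-1/H-9a trans; H-9/H-10 trans; H-3/H-9a trans)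
Conditions: degassed PhMe (5 mM), BHT (cat.), N,O-bis(trimethylsilyl)acetamide (0.2 equiv), base-washed sealed tube, 180 °C
Reagents that add atoms: none
Why: A concerted suprafacial thermal [4+2] cycloaddition in the fused mode forms C9a–C1 and C9–C10; the closest known reaction type is the thermal intramolecular Diels–Alder reaction of N-acyl enamines with N-tethered dienes to hexahydroindoles. The cyclohexene (C1, C9a, C9, C10, C11, C12) is closed by the cycloaddition itself and the pyrrolidine (N4, C3, C2, C1, C9a) by the C1–C9a bond across the three-atom tether N4–C3–C2, both onto the azepinone that already holds the dienophile. H-9 and H-9a come out cis because the Z-alkene is locked in the seven-membered ring, and ethyl on C10 and C2 on C1 come out cis because both sit outside on the (E,Z)-diene. The trans C9a–C1 fusion needs the azepinone ring exo (tether anti), which should be favoured because the endo mode would push C8 and the rest of that ring under the silyloxydiene. The absolute sense is relayed from C3: allylic 1,3-strain keeps C3–H near the plane of the lactam carbonyl, so C18 points to the face away from the diene and ends cis to H-9a. The electronically unbiased pair needs heat, the tether enforces the regiochemistry, and the product is the regiodefined C11=C12 silyl enol ether.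

Step 14
Reactants: 21 tricyclic C11=C12 silyl enol ether; 22 ethyl bromoacetate
Product: 23 tricyclic C11 ketone with a C12 ethoxycarbonylmethyl chain (H-12/H-1 trans; chain trans to the C10 ethyl group)
Conditions: fac-Ir(ppy)3 (1 mol%), 2,6-lutidine, DMF, blue LEDs, rt; aqueous work-up
Reagents that add atoms: ethyl bromoacetate (22), CCOC(=O)CBr
Why: Photoredox radical alkylation of a silyl enol ether: the electrophilic ethoxycarbonylmethyl radical adds to C12 on the face opposite the pseudoaxial C10 ethyl group, which leaves the chain equatorial and trans to C2, and oxidation with desilylation returns the C11 ketone under neutral conditions that do not epimerise C10.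

Step 15
Reactants: 23 tricyclic C11 ketone with a C12 ethoxycarbonylmethyl chain
Product: 25 tetracyclic cis-fused γ-lactone lactam with C13 as CH2 (H-11/H-12 cis; H-10/H-11 trans), via cis-hydroxy ester 24 (not isolated)
Conditions: LiBH(s-Bu)3, THF, −78 → −40 °C; AcOH; then TsOH (cat.), CH2Cl2, rt
Reagents that add atoms: none
Why: In this reduction by a bulky trialkylborohydride the axial trajectory is blocked by the syn-axial C8 methylene of the azepinone, so hydride should enter equatorially and give the axial C11 alkoxide cis to the C12 chain, which lactonises.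

Step 16
Reactants: 25 tetracyclic cis-fused γ-lactone lactam
Product: 27 C13 dimethylaminomethyl lactone (C13 epimers), via lactone lithium enolate 26 (not isolated)
Conditions: LiN(SiMe3)2 (1.1 equiv), THF, −78 °C; then CH2=NMe2+ I−, −78 → 0 °C
Reagents that add atoms: dimethylmethyleneiminium iodide, C=[N+](C)C.[I-]
Why: Mannich reaction of the lactone enolate with the iminium salt: the lactone α-methylene is much more acidic than the lactam α-methylene, and the configuration of the new C13 centre is irrelevant.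

Step 17
Reactants: 27 C13 dimethylaminomethyl lactone
Product: 29 C13 α-methylene lactone lactam, via trimethylammonium iodide 28 (not isolated)
Conditions: MeI, MeOH, rt; then aq. NaHCO3, CH2Cl2, rt
Reagents that add atoms: none
Why: Quaternisation followed by Hofmann-type β-elimination of the β-ammonium lactone gives the exocyclic alkene under bicarbonate conditions too mild for double-bond migration.

Step 18
Reactants: 29 C13 α-methylene lactone lactam
Product: 30 C13-methyl lactone lactam (H-11, H-12, H-13 all cis)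
Conditions: H2 (1 atm), Pd/C, EtOAc, rt
Reagents that add atoms: none
Why: Heterogeneous catalytic hydrogenation should add hydrogen to C13 from the convex face of the cis-fused lactone (the face of H-11 and H-12, away from C1 and C2), so H-13 becomes cis to H-12 and the methyl group sits on the concave face.

Step 19
Reactants: 30 C13-methyl lactone lactam
Product: 31 C5 thiolactam
Conditions: Lawesson's reagent (0.55 equiv), PhMe, 80 °C
Reagents that add atoms: Lawesson's reagent, COc1ccc(cc1)P1(=S)SP(=S)(S1)c1ccc(OC)cc1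
Why: Thionation with Lawesson's reagent is selective for the lactam because amides react far faster than lactones.

Step 20
Reactants: 31 C5 thiolactam
Product: 32 tetracyclic tertiary amine with the C18 TBDPS ether
Conditions: Raney Ni (W-2, washed neutral), EtOH, rt
Reagents that add atoms: none
Why: Raney nickel desulfurisation reduces the thiolactam to the amine and leaves lactone and silyl ether intact.

Step 21
Reactants: 32 tetracyclic tertiary amine with the C18 TBDPS ether
Product: 33 C13-methyl tetracyclic amino alcohol (C18 carbinol)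
Conditions: HF·pyridine, THF, 0 °C → rt; aq. NaHCO3
Reagents that add atoms: none
Why: Fluoride-mediated silyl ether cleavage under acidic buffering avoids base and hence epimerisation at C13.

Step 22
Reactants: 33 C13-methyl tetracyclic amino alcohol
Product: 34 C18 α-amino aldehyde (used crude at once)
Conditions: (COCl)2, DMSO, CH2Cl2, −78 °C; then i-Pr2NEt, −78 → −40 °C
Reagents that add atoms: none
Why: Swern oxidation at low temperature tolerates the tertiary amine and delivers the configurationally labile aldehyde without warming.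

Step 23
Reactants: 34 C18 α-amino aldehyde; 35 ethyl 2-(bromomethyl)acrylate
Product: 38 bis-lactone carrying an α-methylene γ-lactone at C3 (18S; N4 and O18 syn), via allylzinc bromide 36 (not isolated), via syn-hydroxy ester 37 (not isolated)
Conditions: activated Zn dust, THF, 0 °C; then 34, −78 → 0 °C; rt, TsOH (cat.) if needed
Reagents that add atoms: ethyl 2-(bromomethyl)acrylate (35), CCOC(=O)C(=C)CBr
Why: Zinc-mediated Barbier allylation: zinc should bridge the aldehyde oxygen and the N4 lone pair (Cram chelate, reached after nitrogen inversion), the allyl group then adds to the carbonyl face anti to C2 to give the syn amino alcohol (18S), and the zinc alkoxide lactonises onto the ester.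

Step 24
Reactants: 38 bis-lactone carrying an α-methylene γ-lactone at C3
Product: 39 bis-lactone tertiary amine (18S,20S; cis-2,4-disubstituted lactone)
Conditions: H2 (1 atm), Pd/C, EtOAc, rt
Reagents that add atoms: none
Why: Heterogeneous hydrogenation of the exocyclic methylene should occur on the lactone face opposite the bulky C18 substituent, placing the C20 methyl group cis to it.

Step 25
Reactants: 39 bis-lactone tertiary amine
Product: 40 target
Conditions: m-CPBA (1.0 equiv), CH2Cl2, 0 °C
Reagents that add atoms: 3-chloroperoxybenzoic acid, OOC(=O)c1cccc(Cl)c1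
Why: Electrophilic N-oxidation by the peracid takes place at the amine lone pair of the trans-fused invertomer, on the nitrogen face anti to the C3 lactone and to H-9a.

Compound list
1 | N-Boc-L-aspartic acid 4-methyl ester | COC(=O)C[C@H](NC(=O)OC(C)(C)C)C(=O)O | starting material
2 | mixed isobutyl carbonic anhydride of 1 (formed in the flask) | COC(=O)C[C@H](NC(=O)OC(C)(C)C)C(=O)OC(=O)OCC(C)C | intermediate
3 | methyl (3S)-3-(Boc-amino)-4-hydroxybutanoate | COC(=O)C[C@H](NC(=O)OC(C)(C)C)CO | intermediate
4 | methyl (3S)-3-(Boc-amino)-4-(TBDPS-oxy)butanoate | COC(=O)C[C@H](NC(=O)OC(C)(C)C)CO[Si](c1ccccc1)(c1ccccc1)C(C)(C)C | intermediate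
5 | methyl (3S)-3-amino-4-(TBDPS-oxy)butanoate | COC(=O)C[C@H](N)CO[Si](c1ccccc1)(c1ccccc1)C(C)(C)C | intermediate
6 | methyl (3S)-3-(2-nitrophenylsulfonylamino)-4-(TBDPS-oxy)butanoate | COC(=O)C[C@H](NS(=O)(=O)c1ccccc1[N+](=O)[O-])CO[Si](c1ccccc1)(c1ccccc1)C(C)(C)C | intermediate
7 | allyl bromide | C=CCBr | starting material
8 | methyl (3S)-3-[allyl(2-nitrophenylsulfonyl)amino]-4-(TBDPS-oxy)butanoate | COC(=O)C[C@H](N(CC=C)S(=O)(=O)c1ccccc1[N+](=O)[O-])CO[Si](c1ccccc1)(c1ccccc1)C(C)(C)C | intermediate
9 | methyl (3S)-3-(allylamino)-4-(TBDPS-oxy)butanoate | COC(=O)C[C@H](NCC=C)CO[Si](c1ccccc1)(c1ccccc1)C(C)(C)C | intermediate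
10 | pent-4-enoyl chloride | C=CCCC(=O)Cl | starting material
11 | methyl (3S)-3-[allyl(pent-4-enoyl)amino]-4-(TBDPS-oxy)butanoate | COC(=O)C[C@H](N(CC=C)C(=O)CCC=C)CO[Si](c1ccccc1)(c1ccccc1)C(C)(C)C | intermediate
12 | methyl (3S)-4-(TBDPS-oxy)-3-(2-oxo-2,3,4,7-tetrahydro-1H-azepin-1-yl)butanoate (C8=C9 lactam, formed in the flask) | COC(=O)C[C@H](N1CC=CCCC1=O)CO[Si](c1ccccc1)(c1ccccc1)C(C)(C)C | intermediate
13 | methyl (3S)-4-(TBDPS-oxy)-3-(2-oxo-2,3,4,5-tetrahydro-1H-azepin-1-yl)butanoate (ene-lactam, C9=C9a) | COC(=O)C[C@H](N1C=CCCCC1=O)CO[Si](c1ccccc1)(c1ccccc1)C(C)(C)C | intermediate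
14 | (3S)-4-(TBDPS-oxy)-3-(2-oxo-2,3,4,5-tetrahydro-1H-azepin-1-yl)butanal | O=CC[C@H](N1C=CCCCC1=O)CO[Si](c1ccccc1)(c1ccccc1)C(C)(C)C | intermediate
15 | pentan-2-one | CCCC(C)=O | starting material
16 | lithium pent-1-en-2-olate (formed in the flask) | [Li]OC(=C)CCC | intermediate
17 | 1-[(2S)-1-(TBDPS-oxy)-4-hydroxy-6-oxononan-2-yl]-1,3,4,5-tetrahydro-2H-azepin-2-one, both C4 epimers | CCCC(=O)CC(O)C[C@H](N1C=CCCCC1=O)CO[Si](c1ccccc1)(c1ccccc1)C(C)(C)C | intermediate
18 | C4 methanesulfonate of 17 (formed in the flask) | CCCC(=O)CC(OS(C)(=O)=O)C[C@H](N1C=CCCCC1=O)CO[Si](c1ccccc1)(c1ccccc1)C(C)(C)C | intermediate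
19 | 1-[(2S,4E)-1-(TBDPS-oxy)-6-oxonon-4-en-2-yl]-1,3,4,5-tetrahydro-2H-azepin-2-one | CCCC(=O)/C=C/C[C@H](N1C=CCCCC1=O)CO[Si](c1ccccc1)(c1ccccc1)C(C)(C)C | intermediate
20 | 1-[(2S,4E,6Z)-6-(TBS-oxy)-1-(TBDPS-oxy)nona-4,6-dien-2-yl]-1,3,4,5-tetrahydro-2H-azepin-2-one | CC/C=C(O[Si](C)(C)C(C)(C)C)/C=C/C[C@H](N1C=CCCCC1=O)CO[Si](c1ccccc1)(c1ccccc1)C(C)(C)C | intermediate
21 | tricyclic silyl enol ether: cyclohexene (C1, C9a, C9, C10, C11, C12) with 11-OTBS and C11=C12, fused to pyrrolidine (N4, C3, C2, C1, C9a) and azepin-5-one (N4, C5–C9, C9a); 10-ethyl; 3-CH2OTBDPS; H-9/H-9a cis, H-1/H-9a trans, H-9/H-10 trans, H-3/H-9a trans | CC[C@@H]1[C@H]2CCCC(=O)N3[C@H]2[C@H](C[C@H]3CO[Si](c4ccccc4)(c4ccccc4)C(C)(C)C)C=C1O[Si](C)(C)C(C)(C)C | intermediate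
22 | ethyl bromoacetate | CCOC(=O)CBr | starting material
23 | tricyclic C11 ketone with CH2CO2Et at C12 (H-12/H-1 trans, chain trans to ethyl), other centres as in 21 | CC[C@@H]1[C@H]2CCCC(=O)N3[C@H]2[C@H](C[C@H]3CO[Si](c4ccccc4)(c4ccccc4)C(C)(C)C)[C@@H](CC(=O)OCC)C1=O | intermediate
24 | C11 axial alcohol of 23, hydroxyl cis to the C12 chain (formed in the flask) | CC[C@@H]1[C@H]2CCCC(=O)N3[C@H]2[C@H](C[C@H]3CO[Si](c4ccccc4)(c4ccccc4)C(C)(C)C)[C@@H](CC(=O)OCC)[C@H]1O | intermediate
25 | tetracyclic cis-fused γ-lactone lactam, C13 = CH2, H-11/H-12 cis, 3-CH2OTBDPS | CC[C@@H]1[C@H]2CCCC(=O)N3[C@H]2[C@H](C[C@H]3CO[Si](c4ccccc4)(c4ccccc4)C(C)(C)C)[C@@H]2[C@H]1OC(=O)C2 | intermediate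
26 | lithium enolate of lactone 25 (formed in the flask) | CC[C@@H]1[C@H]2CCCC(=O)N3[C@H]2[C@H](C[C@H]3CO[Si](c4ccccc4)(c4ccccc4)C(C)(C)C)[C@@H]2[C@H]1OC(O[Li])=C2 | intermediate
27 | 13-(dimethylaminomethyl) lactone lactam, C13 epimers | CC[C@@H]1[C@H]2CCCC(=O)N3[C@H]2[C@H](C[C@H]3CO[Si](c4ccccc4)(c4ccccc4)C(C)(C)C)[C@@H]2[C@H]1OC(=O)C2CN(C)C | intermediate
28 | trimethylammonium iodide of 27 (formed in the flask) | CC[C@@H]1[C@H]2CCCC(=O)N3[C@H]2[C@H](C[C@H]3CO[Si](c4ccccc4)(c4ccccc4)C(C)(C)C)[C@@H]2[C@H]1OC(=O)C2C[N+](C)(C)C.[I-] | intermediate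
29 | 13-methylene lactone lactam | CC[C@@H]1[C@H]2CCCC(=O)N3[C@H]2[C@H](C[C@H]3CO[Si](c4ccccc4)(c4ccccc4)C(C)(C)C)[C@@H]2[C@H]1OC(=O)C2=C | intermediate
30 | 13-methyl lactone lactam, H-11, H-12 and H-13 cis | CC[C@@H]1[C@H]2CCCC(=O)N3[C@H]2[C@H](C[C@H]3CO[Si](c4ccccc4)(c4ccccc4)C(C)(C)C)[C@@H]2[C@H]1OC(=O)[C@@H]2C | intermediate
31 | C5 thiolactam of 30 | CC[C@@H]1[C@H]2CCCC(=S)N3[C@H]2[C@H](C[C@H]3CO[Si](c4ccccc4)(c4ccccc4)C(C)(C)C)[C@@H]2[C@H]1OC(=O)[C@@H]2C | intermediate
32 | tetracyclic tertiary amine, C18 TBDPS ether | CC[C@@H]1[C@H]2CCCCN3[C@H]2[C@H](C[C@H]3CO[Si](c4ccccc4)(c4ccccc4)C(C)(C)C)[C@@H]2[C@H]1OC(=O)[C@@H]2C | intermediate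
33 | C13-methyl tetracyclic amino alcohol (C18 carbinol) | CC[C@@H]1[C@H]2CCCCN3[C@H]2[C@H](C[C@H]3CO)[C@@H]2[C@H]1OC(=O)[C@@H]2C | intermediate
34 | C18 α-amino aldehyde | CC[C@@H]1[C@H]2CCCCN3[C@H]2[C@H](C[C@H]3C=O)[C@@H]2[C@H]1OC(=O)[C@@H]2C | intermediate
35 | ethyl 2-(bromomethyl)acrylate | CCOC(=O)C(=C)CBr | starting material
36 | [2-(ethoxycarbonyl)allyl]zinc bromide (formed in the flask) | CCOC(=O)C(=C)C[Zn]Br | intermediate
37 | (18S)-hydroxy ester, N4 and O18 syn (formed in the flask) | CC[C@@H]1[C@H]2CCCCN3[C@H]2[C@H](C[C@H]3[C@@H](O)CC(=C)C(=O)OCC)[C@@H]2[C@H]1OC(=O)[C@@H]2C | intermediate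
38 | bis-lactone with (18S)-α-methylene γ-lactone at C3 | CC[C@@H]1[C@H]2CCCCN3[C@H]2[C@H](C[C@H]3[C@@H]2CC(=C)C(=O)O2)[C@@H]2[C@H]1OC(=O)[C@@H]2C | intermediate
39 | bis-lactone tertiary amine, (18S,20S) | CC[C@@H]1[C@H]2CCCCN3[C@H]2[C@H](C[C@H]3[C@@H]2C[C@H](C)C(=O)O2)[C@@H]2[C@H]1OC(=O)[C@@H]2C | intermediate
40 | target, N–O anti to the C3 lactone | CC[C@@H]1[C@H]2CCCC[N@@+]3([O-])[C@H]2[C@H](C[C@H]3[C@@H]2C[C@H](C)C(=O)O2)[C@@H]2[C@H]1OC(=O)[C@@H]2C | target

Total step count: 25.
Longest linear sequence: 25 steps, from 1 to 40; compounds 7, 10, 15, 22 and 35 are bought and enter directly.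

Steps most likely to fail

Step 13. The electronically unbiased pair may cycloadd too slowly, so that the silyl dienol ether is lost to protodesilylation or polymerisation, or exo and π-facial control may erode.

Step 23. Chelation control may be lost, giving Felkin–Anh addition and the C18 epimer, and the α-amino aldehyde may epimerise at C3 before it reacts. The fallback moves from the cyclic Barbier transition state to an open, Lewis-acid-chelated Hosomi–Sakurai allylation; it sets out from 34 and comes back at 38. The aldehyde would be precomplexed with SnCl4 (CH2Cl2, −78 °C) so that tin locks N4 and the carbonyl oxygen in a five-membered chelate. Commercial ethyl 2-(trimethylsilylmethyl)acrylate would then add anti to C2 to give the hydroxy ester 37, and TsOH would close it to 38. No compound outside the list arises (F0).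

Step 15. Hydride may be delivered to the wrong face of the C11 ketone, or enolisation may epimerise C10.

Further compounds
F0 | step 23 | none | none
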